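**Strategy.** Ring B is closed last, at its only olefin. In labdane numbering, the trisubstituted C7=C8 double bond (C8 carries the vinylic methyl) is made by ring-closing olefin metathesis of a monocyclic ring A enone that carries an allyl group on C5 and a but-2-en-2-yl group on C9. One operation forms ring B and the target alkene without regiochemical ambiguity. The C9 and C10 stereocentres of the precursor come in one event from a ketal Claisen rearrangement that transfers a single catalyst-set carbinol centre. C5 and C3 are then relayed by substrate control, and C13 with its chain is bought as (S)-citronellol.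

Key step: step 10

Assumption: labdane numbering is used throughout (C3 ring carbinol carbon, C4 gem-dimethyl carbon, C5/C10 ring-fusion carbons, C7=C8 ring olefin, C9 side-chain-bearing ring carbon, C13 side-chain methine, C15 primary oxygenated carbon); the target is (3S,5R,9S,10R,13S)-labd-7-ene-3,15-diyl diformate.

Step 1
Reactants: 1 (S)-citronellol
Product: 2 (S)-citronellyl triisopropylsilyl ether
Conditions: iPr3SiCl, imidazole, DMF, rt
Reagents that add atoms: triisopropylsilyl chloride, CC(C)[Si](Cl)(C(C)C)C(C)C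
Why: Imidazole-promoted silylation of the primary alcohol gives a silyl ether that should survive ozone, organometallic reagents, weak acid at 140 °C and dissolving lithium, and the C13 stereocentre bought with 1 is not touched.

Step 2
Reactants: 2 (S)-citronellyl triisopropylsilyl ether
Product: 4 (4S)-4-methyl-6-(triisopropylsilyloxy)hexanal, via secondary ozonide 3 (not isolated)
Conditions: O3, CH2Cl2, −78 °C; then PPh3, −78 °C to rt
Reagents that add atoms: ozone, [O-][O+]=O
Why: Ozonolysis with reductive work-up cleaves the trisubstituted olefin and leaves an aldehyde whose carbonyl carbon is the future C9, with the remote C13 centre unchanged.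

Step 3
Reactants: 4 (4S)-4-methyl-6-(triisopropylsilyloxy)hexanal; 5 3-(triphenylphosphoranylidene)butan-2-one
Product: 6 (3E,7S)-3,7-dimethyl-9-(triisopropylsilyloxy)non-3-en-2-one
Conditions: toluene, 90 °C
Reagents that add atoms: none
Why: Wittig olefination with a stabilised ylide should give the E trisubstituted enone, which brings in C8 with its methyl group and the acetyl carbon that will carry the controlling stereocentre.

Step 4
Reactants: 6 (3E,7S)-3,7-dimethyl-9-(triisopropylsilyloxy)non-3-en-2-one
Product: 7 (2R,3E,7S)-3,7-dimethyl-9-(triisopropylsilyloxy)non-3-en-2-ol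
Conditions: (S)-2-methyl-CBS-oxazaborolidine (10 mol %), catecholborane, toluene, −78 °C
Reagents that add atoms: none
Why: Corey–Bakshi–Shibata reduction of the methyl alkenyl ketone with the (S)-oxazaborolidine (alkenyl group as the large substituent) should give the R carbinol, the one stereocentre set by catalysis from which C9, C10, C5 and C3 are relayed.

Step 5
Reactants: 8 2,6-dimethylcyclohexanone (cis/trans mixture)
Product: 9 1,1-dimethoxy-2,6-dimethylcyclohexane
Conditions: HC(OMe)3, MeOH, TsOH (cat.), 50 °C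
Reagents that add atoms: trimethyl orthoformate, COC(OC)OC
Why: Acid-catalysed ketalisation driven by the orthoformate converts the hindered ketone into the dimethyl ketal needed for alcohol exchange.

Step 6
Reactants: 7 (2R,3E,7S)-3,7-dimethyl-9-(triisopropylsilyloxy)non-3-en-2-ol; 9 1,1-dimethoxy-2,6-dimethylcyclohexane
Product: 12 (2R)-2,6-dimethyl-2-[(2E,4S,7S)-3,7-dimethyl-9-(triisopropylsilyloxy)non-2-en-4-yl]cyclohexan-1-one (C6 epimers), via mixed methyl allyl ketal 10 (not isolated), via allyl enol ether 11 (not isolated)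
Conditions: EtCO2H (cat.), xylene, 140 °C, MeOH distilled off
Reagents that add atoms: none
Why: Ketal Claisen rearrangement, in which exchange of one methoxy group for 7, loss of methanol to the tetrasubstituted allyl cyclohexenyl ether and a [3,3] shift through a chair transition state with the carbinol methyl equatorial should transfer the C–O stereocentre to C9 and, because the ring fixes the enol ether geometry (ring CH2 equatorial, methyl axial), to the quaternary C10 in the same event.

Step 7
Reactants: 12 (2R)-2,6-dimethyl-2-[(2E,4S,7S)-3,7-dimethyl-9-(triisopropylsilyloxy)non-2-en-4-yl]cyclohexan-1-one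
Product: 14 (6R)-2,6-dimethyl-6-[(2E,4S,7S)-3,7-dimethyl-9-(triisopropylsilyloxy)non-2-en-4-yl]cyclohex-2-en-1-one, via trimethylsilyl enol ether 13 (not isolated)
Conditions: Me3SiOTf, Et3N, CH2Cl2, 0 °C; then Pd(OAc)2, MeCN, rt
Reagents that add atoms: none
Why: Saegusa–Ito oxidation, in which the ketone can enolise only toward C4 and β-hydride elimination of the palladium enolate into the ring should give the conjugated endocyclic enone, erasing the unspecified C4 centre.

Step 8
Reactants: 14 (6R)-2,6-dimethyl-6-[(2E,4S,7S)-3,7-dimethyl-9-(triisopropylsilyloxy)non-2-en-4-yl]cyclohex-2-en-1-one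
Product: 15 (6R)-1-allyl-2,6-dimethyl-6-[(2E,4S,7S)-3,7-dimethyl-9-(triisopropylsilyloxy)non-2-en-4-yl]cyclohex-2-en-1-ol (C1 epimers)
Conditions: CH2=CHCH2MgBr, THF, −78 to 0 °C; then NH4Cl (aqueous)
Reagents that add atoms: allylmagnesium bromide, C=CC[Mg]Br
Why: Grignard 1,2-addition of the small allyl nucleophile to the hindered, non-enolisable enone carbonyl should give the tertiary allylic alcohol, whose new carbinol centre (either epimer) is erased in step 9.

Step 9
Reactants: 15 (6R)-1-allyl-2,6-dimethyl-6-[(2E,4S,7S)-3,7-dimethyl-9-(triisopropylsilyloxy)non-2-en-4-yl]cyclohex-2-en-1-ol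
Product: 16 (4R)-3-allyl-2,4-dimethyl-4-[(2E,4S,7S)-3,7-dimethyl-9-(triisopropylsilyloxy)non-2-en-4-yl]cyclohex-2-en-1-one
Conditions: pyridinium chlorochromate (C5H5NH)[CrO3Cl], 4 Å molecular sieves, CH2Cl2, rt
Reagents that add atoms: pyridinium chlorochromate, [O-][Cr](=O)(=O)Cl.c1cc[nH+]cc1
Why: Dauben–Babler oxidative 1,3-transposition, in which the tertiary allylic chromate ester undergoes a [3,3] shift that places oxygen on C3 and is then oxidised, should give the enone with its carbonyl at C3 and the allyl group on C5.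

Step 10
Reactants: 16 (4R)-3-allyl-2,4-dimethyl-4-[(2E,4S,7S)-3,7-dimethyl-9-(triisopropylsilyloxy)non-2-en-4-yl]cyclohex-2-en-1-one
Product: 17 (9S,10R,13S)-15-(triisopropylsilyloxy)-19-norlabda-4,7-dien-3-one (bicyclic dienone)
Conditions: second-generation Grubbs catalyst RuCl2(=CHPh)(H2IMes)(PCy3) (5 mol %), CH2Cl2 (0.005 M), 40 °C
Reagents that add atoms: none
Why: The ruthenium benzylidene exchanges onto the unhindered monosubstituted allyl olefin on C5, the resulting alkylidene at C7 undergoes intramolecular [2+2] cycloaddition with the trisubstituted olefin of the but-2-en-2-yl group, and cycloreversion expels propene, so that C7 and C8 are joined as the ring B double bond. The closest known reaction type is ring-closing olefin metathesis of a terminal olefin with a 1,1,2-trisubstituted olefin to give a trisubstituted cyclohexene under N-heterocyclic-carbene ruthenium catalysis. Ring B (C5, C6, C7, C8, C9, C10) is closed as a six-membered ring with both reacting carbons becoming the endocyclic olefin, the only ring size the two olefin arms can reach. No stereocentre is created; C9 and C10 from step 6 are spectators, and the vinylic methyl ends on C8 because it already sits on the olefin carbon that stays in the ring. The step needs chemoselectivity for the two isolated olefins over the enone olefin and against migration of the allyl double bond; the substrate secures this because the C4=C5 olefin is tetrasubstituted and electron-poor and the two arms sit 1,6 on the C5–C10–C9 backbone, which should make closure fast.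

Step 11
Reactants: 17 (9S,10R,13S)-15-(triisopropylsilyloxy)-19-norlabda-4,7-dien-3-one
Product: 19 (5R,9S,10R,13S)-15-(triisopropylsilyloxy)labd-7-en-3-one, via lithium enolate 18 (not isolated)
Conditions: Li (2.1 equiv), NH3(l)/THF, H2O (1.0 equiv), −78 °C; then MeI, −78 to −33 °C
Reagents that add atoms: iodomethane, CI
Why: Birch-type reductive alkylation of the enone, in which the C5 carbanion is protonated axially on the face opposite the angular C10 methyl to give the trans ring fusion and the regiodefined C3–C4 lithium enolate is C-methylated to complete the gem-dimethyl group, while the isolated C7=C8 olefin is not reduced.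

Step 12
Reactants: 19 (5R,9S,10R,13S)-15-(triisopropylsilyloxy)labd-7-en-3-one
Product: 20 (3S,5R,9S,10R,13S)-15-(triisopropylsilyloxy)labd-7-en-3-ol
Conditions: NaBH4, MeOH, 0 °C
Reagents that add atoms: none
Why: Borohydride reduction of the 4,4-dimethyl-3-ketone of the trans-decalin by axial hydride attack from the α face, away from the axial C4 and C10 methyl groups, should give the equatorial 3β (3S) alcohol.

Step 13
Reactants: 20 (3S,5R,9S,10R,13S)-15-(triisopropylsilyloxy)labd-7-en-3-ol
Product: 21 (3S,5R,9S,10R,13S)-labd-7-ene-3,15-diol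
Conditions: Bu4NF, THF, rt
Reagents that add atoms: none
Why: Fluoride-induced desilylation frees the primary C15 alcohol without affecting the olefin or any stereocentre.

Step 14
Reactants: 21 (3S,5R,9S,10R,13S)-labd-7-ene-3,15-diol
Product: 22 (3S,5R,9S,10R,13S)-labd-7-ene-3,15-diyl diformate
Conditions: HCO2H and Ac2O premixed (50 °C) to give HCO2Ac; then pyridine, DMAP (cat.), CH2Cl2, 0 °C
Reagents that add atoms: formic acid, O=CO (delivered as formic acetic anhydride, CC(=O)OC=O)
Why: Acylation with the mixed anhydride transfers the more electrophilic formyl group to both the primary and the hindered secondary hydroxyl, giving the diformate without touching any stereocentre.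

**Compound list**

1 | (S)-citronellol, (3S)-3,7-dimethyloct-6-en-1-ol | CC(C)=CCC[C@H](C)CCO | starting material
2 | (S)-citronellyl triisopropylsilyl ether | CC(C)=CCC[C@H](C)CCO[Si](C(C)C)(C(C)C)C(C)C | intermediate
3 | secondary ozonide (1,2,4-trioxolane) of 2 | CC1(C)OOC(CC[C@H](C)CCO[Si](C(C)C)(C(C)C)C(C)C)O1 | intermediate
4 | (4S)-4-methyl-6-(triisopropylsilyloxy)hexanal | O=CCC[C@H](C)CCO[Si](C(C)C)(C(C)C)C(C)C | intermediate
5 | 3-(triphenylphosphoranylidene)butan-2-one | CC(=O)C(C)=P(c1ccccc1)(c1ccccc1)c1ccccc1 | starting material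
6 | (3E,7S)-3,7-dimethyl-9-(triisopropylsilyloxy)non-3-en-2-one | CC(=O)/C(C)=C/CC[C@H](C)CCO[Si](C(C)C)(C(C)C)C(C)C | intermediate
7 | (2R,3E,7S)-3,7-dimethyl-9-(triisopropylsilyloxy)non-3-en-2-ol | C[C@@H](O)/C(C)=C/CC[C@H](C)CCO[Si](C(C)C)(C(C)C)C(C)C | intermediate
8 | 2,6-dimethylcyclohexanone (cis/trans mixture) | CC1CCCC(C)C1=O | starting material
9 | 1,1-dimethoxy-2,6-dimethylcyclohexane | COC1(OC)C(C)CCCC1C | intermediate
10 | mixed ketal, 1-methoxy-2,6-dimethyl-1-{[(2R,3E,7S)-3,7-dimethyl-9-(triisopropylsilyloxy)non-3-en-2-yl]oxy}cyclohexane | COC1(O[C@H](C)/C(C)=C/CC[C@H](C)CCO[Si](C(C)C)(C(C)C)C(C)C)C(C)CCCC1C | intermediate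
11 | allyl enol ether, 2,6-dimethyl-1-{[(2R,3E,7S)-3,7-dimethyl-9-(triisopropylsilyloxy)non-3-en-2-yl]oxy}cyclohex-1-ene | CC1CCCC(C)=C1O[C@H](C)/C(C)=C/CC[C@H](C)CCO[Si](C(C)C)(C(C)C)C(C)C | intermediate
12 | (2R)-2,6-dimethyl-2-[(2E,4S,7S)-3,7-dimethyl-9-(triisopropylsilyloxy)non-2-en-4-yl]cyclohexan-1-one (C6 epimers; ring C2 is C10, side-chain C4 is C9) | O=C1C(C)CCC[C@]1(C)[C@H](/C(C)=C/C)CC[C@H](C)CCO[Si](C(C)C)(C(C)C)C(C)C | intermediate
13 | trimethylsilyl enol ether of 12 | C[Si](C)(C)OC1=C(C)CCC[C@]1(C)[C@H](/C(C)=C/C)CC[C@H](C)CCO[Si](C(C)C)(C(C)C)C(C)C | intermediate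
14 | (6R)-2,6-dimethyl-6-[(2E,4S,7S)-3,7-dimethyl-9-(triisopropylsilyloxy)non-2-en-4-yl]cyclohex-2-en-1-one | O=C1C(C)=CCC[C@]1(C)[C@H](/C(C)=C/C)CC[C@H](C)CCO[Si](C(C)C)(C(C)C)C(C)C | intermediate
15 | (6R)-1-allyl-2,6-dimethyl-6-[(2E,4S,7S)-3,7-dimethyl-9-(triisopropylsilyloxy)non-2-en-4-yl]cyclohex-2-en-1-ol (C1 epimers) | OC1(CC=C)C(C)=CCC[C@]1(C)[C@H](/C(C)=C/C)CC[C@H](C)CCO[Si](C(C)C)(C(C)C)C(C)C | intermediate
16 | (4R)-3-allyl-2,4-dimethyl-4-[(2E,4S,7S)-3,7-dimethyl-9-(triisopropylsilyloxy)non-2-en-4-yl]cyclohex-2-en-1-one | O=C1CC[C@](C)([C@H](/C(C)=C/C)CC[C@H](C)CCO[Si](C(C)C)(C(C)C)C(C)C)C(CC=C)=C1C | intermediate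
17 | (9S,10R,13S)-15-(triisopropylsilyloxy)-19-norlabda-4,7-dien-3-one | CC1=CCC2=C(C)C(=O)CC[C@]2(C)[C@H]1CC[C@H](C)CCO[Si](C(C)C)(C(C)C)C(C)C | intermediate
18 | lithium C3–C4 enolate of 19 lacking one C4 methyl (5R,9S,10R,13S) | [Li+].CC1=CC[C@H]2C(C)=C([O-])CC[C@]2(C)[C@H]1CC[C@H](C)CCO[Si](C(C)C)(C(C)C)C(C)C | intermediate
19 | (5R,9S,10R,13S)-15-(triisopropylsilyloxy)labd-7-en-3-one | CC1=CC[C@H]2C(C)(C)C(=O)CC[C@]2(C)[C@H]1CC[C@H](C)CCO[Si](C(C)C)(C(C)C)C(C)C | intermediate
20 | (3S,5R,9S,10R,13S)-15-(triisopropylsilyloxy)labd-7-en-3-ol | CC1=CC[C@H]2C(C)(C)[C@@H](O)CC[C@]2(C)[C@H]1CC[C@H](C)CCO[Si](C(C)C)(C(C)C)C(C)C | intermediate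
21 | (3S,5R,9S,10R,13S)-labd-7-ene-3,15-diol | CC1=CC[C@H]2C(C)(C)[C@@H](O)CC[C@]2(C)[C@H]1CC[C@H](C)CCO | intermediate
22 | (3S,5R,9S,10R,13S)-labd-7-ene-3,15-diyl diformate (CNP0137609.1) | CC1=CC[C@H]2C(C)(C)[C@@H](OC=O)CC[C@]2(C)[C@H]1CC[C@H](C)CCOC=O | target

**Step count.** Total: 14 steps. Longest linear sequence: 13 steps (steps 1–4 and 6–14 from 1; step 5 is a one-step branch).

**Steps most likely to fail**

Step 6 (ketal Claisen rearrangement). The hindered mixed ketal may form only sluggishly, the secondary allylic alcohol may ionise and eliminate under acid at 140 °C before the enol ether rearranges, and leakage through a boat transition state would erode the C9/C10 relationship. The fallback sets out from 7 and comes back at 16: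
- 7 would be heated with triethyl orthopropionate and catalytic propionic acid (Johnson–Claisen rearrangement, same chair-controlled transfer to C9) to give ethyl (4E)-2,4-dimethyl-3-[(3S)-3-methyl-5-(triisopropylsilyloxy)pentyl]hex-4-enoate F1 as a C10 epimer mixture.
- DIBAL-H at −78 °C would give the corresponding aldehyde F2.
- Robinson annulation with ethyl vinyl ketone (Michael addition through the enamine of a chiral primary amine to create C10, then KOH/MeOH aldol condensation) would give 2,4-dimethyl-4-substituted cyclohex-2-enone F3.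
- Copper-mediated conjugate allylation (CH2=CHCH2MgBr, CuBr·SMe2, Me3SiCl) would give the 3-allyl trimethylsilyl enol ether F4.
- Saegusa–Ito oxidation of F4 with Pd(OAc)2 would re-form the enone with the allyl group on C5, which is 16.

Step 10 (ring-closing metathesis). Closure onto the hindered trisubstituted olefin may be slower than ruthenium-hydride migration of the allyl double bond into conjugation with the enone, or slower than intermolecular metathesis. The fallback sets out from 16 and comes back at 20:
- 16 would be reductively methylated under the conditions of step 11 to the monocyclic 3-allyl-2,2,4-trimethyl-4-substituted cyclohexanone F5.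
- NaBH4 reduction would give the cyclohexanol F6.
- Ozonolysis of both isolated olefins (O3, then PPh3) would give the keto-aldehyde F7 (C7 aldehyde, C8 methyl ketone).
- Intramolecular McMurry coupling (TiCl3(DME)1.5, Zn–Cu couple, DME, reflux; low-valent titanium) would form the same C7=C8 bond and give 20.

Step 9 (oxidative transposition). The hindered tertiary allylic alcohol may dehydrate to trienes, or the chromium oxidant may attack the allyl group faster than the chromate ester rearranges. The fallback sets out from 15 and comes back at 16: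
- 15 would be isomerised by perrhenate-catalysed 1,3-hydroxyl transposition (Ph3SiOReO3, Et2O, 0 °C) to the secondary allylic alcohol 3-allyl-2,4-dimethyl-4-substituted cyclohex-2-en-1-ol F8.
- Oxidation of F8 with Dess–Martin periodinane would give 16.

**Further compounds**

F1 | step 6 | ethyl (4E)-2,4-dimethyl-3-[(3S)-3-methyl-5-(triisopropylsilyloxy)pentyl]hex-4-enoate (C2 epimers, C3 configured as C9 of 12) | CCOC(=O)C(C)[C@H](/C(C)=C/C)CC[C@H](C)CCO[Si](C(C)C)(C(C)C)C(C)C
F2 | step 6 | (4E)-2,4-dimethyl-3-[(3S)-3-methyl-5-(triisopropylsilyloxy)pentyl]hex-4-enal (C2 epimers) | O=CC(C)[C@H](/C(C)=C/C)CC[C@H](C)CCO[Si](C(C)C)(C(C)C)C(C)C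
F3 | step 6 | 2,4-dimethyl-4-[(2E,4S,7S)-3,7-dimethyl-9-(triisopropylsilyloxy)non-2-en-4-yl]cyclohex-2-en-1-one (C10 configured as in 16) | O=C1CC[C@](C)([C@H](/C(C)=C/C)CC[C@H](C)CCO[Si](C(C)C)(C(C)C)C(C)C)C=C1C
F4 | step 6 | trimethylsilyl enol ether of the 3-allyl conjugate adduct of F3 (C5 epimers) | C[Si](C)(C)OC1=C(C)C(CC=C)[C@](C)(CC1)[C@H](/C(C)=C/C)CC[C@H](C)CCO[Si](C(C)C)(C(C)C)C(C)C
F5 | step 10 | 3-allyl-2,2,4-trimethyl-4-[(2E,4S,7S)-3,7-dimethyl-9-(triisopropylsilyloxy)non-2-en-4-yl]cyclohexan-1-one (C5 H trans to C10 methyl) | O=C1CC[C@](C)([C@H](/C(C)=C/C)CC[C@H](C)CCO[Si](C(C)C)(C(C)C)C(C)C)[C@@H](CC=C)C1(C)C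
F6 | step 10 | cyclohexanol from reduction of F5 (C3 configured as in 20) | O[C@H]1CC[C@](C)([C@H](/C(C)=C/C)CC[C@H](C)CCO[Si](C(C)C)(C(C)C)C(C)C)[C@@H](CC=C)C1(C)C
F7 | step 10 | keto-aldehyde from F6 (C7 aldehyde, C8 methyl ketone) | O[C@H]1CC[C@](C)([C@H](C(C)=O)CC[C@H](C)CCO[Si](C(C)C)(C(C)C)C(C)C)[C@@H](CC=O)C1(C)C
F8 | step 9 | 3-allyl-2,4-dimethyl-4-[(2E,4S,7S)-3,7-dimethyl-9-(triisopropylsilyloxy)non-2-en-4-yl]cyclohex-2-en-1-ol (C1 epimers) | OC1CC[C@](C)([C@H](/C(C)=C/C)CC[C@H](C)CCO[Si](C(C)C)(C(C)C)C(C)C)C(CC=C)=C1C
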